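**Plan**

- Retrosynthetic cuts, in order: the C3–O ester bond; the C6=C7/C8=O enone back to a C8=C9 olefin with sp3 C7; the C3 and C4 oxygens and C5–H back to a Δ4-3-ketone; C4=C5 (aldol); C1–C10 (Michael addition to ethyl vinyl ketone).
- Enabling feature: ring B (C5–C10) carries the C10 methyl and the three-carbon C11 unit on C7 in the 1,4-relationship of carvone, and C7 finishes as an sp2 carbon of the enone, so its carvone stereocentre can steer quaternary C10 and then vanish.
- Forward: ring B is the ring of (R)-carvone, hydrated and silylated; its extended dienolate is joined to ethyl vinyl ketone at C10, and aldol condensation then closes ring A.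
- Ring A is set by Li/NH3 reductive silylation, Rubottom oxidation and NaBH4; after esterification at O3 a silicon tether from O11 oxygenates C8, and oxidation plus dehydrogenation give the enone.
- Stereochemistry: C7 of carvone sets C10 (anti attack); the C10 methyl sets C5 (trans fusion), C4 (α-OH) and C3 (β-O); the acyl stereocentre comes from (R)-2-methylbutanoic acid.

Key step: step 3

Remark: eudesmane numbering is used throughout (ring A = C1–C5 and C10, ring B = C5–C10, C11 = carbinol carbon on C7); β is the face of the C10 methyl, α the other face; the anti course of step 3 is assumed from the conformational argument given there.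

**Route**

Step 1
Reactants: 1 (R)-carvone
Product: 2 (5R)-5-(2-hydroxypropan-2-yl)-2-methylcyclohex-2-en-1-one
Conditions: 50% aq. H2SO4, 0 °C
Reagents that add atoms: water, O
Why: Markovnikov acid-catalysed hydration of the isopropenyl group through its tertiary cation (alkene hydration) should leave the conjugated enone and the C7 stereocentre untouched.

Step 2
Reactants: 2 (5R)-5-(2-hydroxypropan-2-yl)-2-methylcyclohex-2-en-1-one
Product: 3 (5R)-2-methyl-5-[2-(triethylsilyloxy)propan-2-yl]cyclohex-2-en-1-one
Conditions: Et3SiOTf, 2,6-lutidine, CH2Cl2, −78 → 0 °C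
Reagents that add atoms: triethylsilyl trifluoromethanesulfonate, CC[Si](CC)(CC)OS(=O)(=O)C(F)(F)F
Why: Silyl ether protection of a hindered tertiary alcohol with a silyl triflate and a hindered pyridine base is routine, and 2,6-lutidine does not enolise the enone at low temperature.

Step 3
Reactants: 3 (5R)-2-methyl-5-[2-(triethylsilyloxy)propan-2-yl]cyclohex-2-en-1-one; 4 ethyl vinyl ketone
Product: 6 (2R,5S)-2-methyl-2-(3-oxopentyl)-5-[2-(triethylsilyloxy)propan-2-yl]cyclohex-3-en-1-one (new chain anti to the C7 side chain), via potassium dienolate 5 (not isolated)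
Conditions: t-BuOK (0.3 equiv), t-BuOH/THF (1:3), −20 °C; 4 added slowly; → 0 °C
Reagents that add atoms: none
Why: t-BuOK reversibly removes a γ-proton at C8 of 3 to give the through-conjugated potassium dienolate 5, which adds through C10, its α-carbon and the site of highest electron density, to the β-carbon of 4; protonation of the chain enolate by t-BuOH then leaves the olefin at C8=C9, where it cannot return to conjugation past quaternary C10. The closest known reaction type is the deconjugative α-alkylation and α-Michael addition (cyanoethylation, vinyl ketone addition) of 2-alkylcyclohexenone dienolates under t-BuOK/t-BuOH. No ring is closed. The new quaternary stereocentre C10 is controlled only by C7: 5 is the 1-oxido analogue of α-phellandrene, whose C5 substituent can sit pseudoaxially and screen that face of the diene across the ring, so 4 should enter from the α-face, anti to the bulky silyloxy-isopropyl group, leaving the methyl β. The step needs α- over γ- and α′-attack, mono-addition and anti facial attack; the first two are secured by equilibrating protic conditions with a potassium counter-ion and slow addition of 4 at low temperature, the third by the size of the C7 substituent together with the absence of any sp3 neighbour at C10 that could impose an opposing axial-attack preference. The C10 epimer is a diastereomer of 6 and is removed by chromatography at this stage.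

Step 4
Reactants: 6 (2R,5S)-2-methyl-2-(3-oxopentyl)-5-[2-(triethylsilyloxy)propan-2-yl]cyclohex-3-en-1-one
Product: 8 11-(triethylsilyloxy)eudesma-4,8-dien-3-one (7β side chain, 10β methyl), via ketol 7 (not isolated)
Conditions: NaOMe (0.5 equiv), MeOH, 25 → 45 °C
Reagents that add atoms: none
Why: Intramolecular aldol condensation (second stage of a Robinson annulation): the C4 enolate of the ethyl ketone adds to the C5 ketone in a 6-exo closure and ketol 7 dehydrates to the tetrasubstituted enone, while the C8=C9 olefin cannot move past quaternary C10 and the tertiary silyl ether tolerates methoxide.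

Step 5
Reactants: 8 11-(triethylsilyloxy)eudesma-4,8-dien-3-one
Product: 10 3-(trimethylsilyloxy)-11-(triethylsilyloxy)-5α-eudesma-3,8-diene, via lithium enolate 9 (not isolated)
Conditions: Li, NH3(l)/THF, t-BuOH (1 equiv), −78 °C; NH3 evaporated; then Me3SiCl, Et3N, THF, −78 → 0 °C
Reagents that add atoms: chlorotrimethylsilane, C[Si](C)(C)Cl
Why: Dissolving-metal reduction with regiospecific enolate trapping (reductive silylation): C5 is protonated axially from the α-face, anti to the C10 methyl, which sets the trans ring fusion, and the C3 enolate 9 is captured as the Δ3 silyl enol ether, while the isolated C8=C9 olefin and the silyl ether are not reduced.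

Step 6
Reactants: 10 3-(trimethylsilyloxy)-11-(triethylsilyloxy)-5α-eudesma-3,8-diene
Product: 12 4α,11-dihydroxy-5α-eudesm-8-en-3-one (4β methyl), via silyloxy ketone 11 (not isolated)
Conditions: mCPBA (1.05 equiv), NaHCO3, CH2Cl2, −20 °C; then HF·pyridine, THF, 0 → 25 °C
Reagents that add atoms: mCPBA (3-chloroperoxybenzoic acid), OOC(=O)c1cccc(Cl)c1
Why: Rubottom oxidation: the electron-rich tetrasubstituted silyl enol ether should be epoxidised far faster than the hindered disubstituted C8=C9 olefin and from the α-face, opposite the 1,3-diaxial C10 methyl, so that after silyl migration the C4 oxygen is α and the methyl β; HF·pyridine then removes both silyl groups.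

Step 7
Reactants: 12 4α,11-dihydroxy-5α-eudesm-8-en-3-one
Product: 13 5α-eudesm-8-ene-3β,4α,11-triol
Conditions: NaBH4, MeOH, −20 → 0 °C
Reagents that add atoms: none
Why: Borohydride reduction by axial hydride delivery from the α-face, the β-face being screened by the axial C4 methyl, should give the equatorial 3β-alcohol trans to the C4 hydroxyl.

Step 8
Reactants: 13 5α-eudesm-8-ene-3β,4α,11-triol; 14 (R)-2-methylbutanoic acid
Product: 15 4α,11-dihydroxy-5α-eudesm-8-en-3β-yl (R)-2-methylbutanoate
Conditions: DCC, DMAP (cat.), CH2Cl2, 0 → 25 °C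
Reagents that add atoms: none
Why: Steglich esterification should acylate only the secondary C3 hydroxyl because the other two hydroxyls are tertiary, and the α-stereocentre of the acid is not at risk under carbodiimide/DMAP conditions at this temperature.

Step 9
Reactants: 15 4α,11-dihydroxy-5α-eudesm-8-en-3β-yl (R)-2-methylbutanoate
Product: 18 4α,8β,11-trihydroxy-5α-eudesman-3β-yl (R)-2-methylbutanoate, via bis(dimethylsilyl) ether 16 (not isolated), via oxasilolane 17 (not isolated)
Conditions: HMe2SiCl, Et3N, DMAP (cat.), CH2Cl2, 0 → 25 °C; filtration and solvent change; Pt2[(CH2=CHSiMe2)2O]3 (Karstedt catalyst, zerovalent platinum, 1 mol %), toluene, 60 °C; then KF, KHCO3, 30% H2O2, THF/MeOH, 25 °C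
Reagents that add atoms: hydrogen peroxide, OO
Why: Tamao intramolecular hydrosilylation of a homoallylic alcohol followed by Tamao–Fleming oxidation: the Si–H tethered to O11 should close the five-membered oxasilolane onto C8 (5-exo, β-face, cis to the C7 side chain) in preference to 6-endo closure onto neopentyl C9, and oxidation with retention places the hydroxyl at C8β, so the tether enforces a regiochemistry that intermolecular hydration of this olefin would not guarantee; the silyl group on O4 is lost in the oxidation.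

Step 10
Reactants: 18 4α,8β,11-trihydroxy-5α-eudesman-3β-yl (R)-2-methylbutanoate
Product: 19 4α,11-dihydroxy-8-oxo-5α-eudesman-3β-yl (R)-2-methylbutanoate (7α-H)
Conditions: Dess–Martin periodinane, pyridine, CH2Cl2, 0 → 25 °C
Reagents that add atoms: none
Why: Dess–Martin oxidation should convert the only secondary alcohol into the ketone under buffered, non-basic conditions that spare the retro-aldol-prone β-hydroxy ketone, the tertiary alcohols and the ester.

Step 11
Reactants: 19 4α,11-dihydroxy-8-oxo-5α-eudesman-3β-yl (R)-2-methylbutanoate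
Product: 20 4α,11-dihydroxy-8-oxo-5α-eudesm-6-en-3β-yl (R)-2-methylbutanoate (CNP0201989.1)
Conditions: IBX, 4-methoxypyridine N-oxide, DMSO, 25 → 40 °C
Reagents that add atoms: none
Why: IBX dehydrogenation of a ketone through its enol: desaturation is possible only towards C6–C7 because C10 carries no hydrogen, it erases the C7 stereocentre, the α-substituted enone cannot over-oxidise, and the N-oxide complex allows reaction near room temperature, which spares the tertiary aldol unit.

**Compound list**

1 | (R)-carvone | CC1=CC[C@H](CC1=O)C(C)=C | starting material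
2 | (5R)-5-(2-hydroxypropan-2-yl)-2-methylcyclohex-2-en-1-one | CC1=CC[C@H](CC1=O)C(C)(C)O | intermediate
3 | (5R)-2-methyl-5-[2-(triethylsilyloxy)propan-2-yl]cyclohex-2-en-1-one | CC1=CC[C@H](CC1=O)C(C)(C)O[Si](CC)(CC)CC | intermediate
4 | ethyl vinyl ketone (pent-1-en-3-one) | C=CC(=O)CC | starting material
5 | potassium (5S)-2-methyl-5-[2-(triethylsilyloxy)propan-2-yl]cyclohexa-1,3-dien-1-olate (C7 arranged as in 3) | CC1=C([O-])C[C@@H](C=C1)C(C)(C)O[Si](CC)(CC)CC.[K+] | intermediate
6 | (2R,5S)-2-methyl-2-(3-oxopentyl)-5-[2-(triethylsilyloxy)propan-2-yl]cyclohex-3-en-1-one | CCC(=O)CC[C@]1(C)C=C[C@H](CC1=O)C(C)(C)O[Si](CC)(CC)CC | intermediate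
7 | 5-hydroxy-11-(triethylsilyloxy)eudesm-8-en-3-one (ketol, C4 and C5 not defined) | O=C1CC[C@]2(C)C=C[C@H](CC2(O)C1C)C(C)(C)O[Si](CC)(CC)CC | intermediate
8 | 11-(triethylsilyloxy)eudesma-4,8-dien-3-one (7β side chain, 10β methyl) | O=C1CC[C@]2(C)C=C[C@H](CC2=C1C)C(C)(C)O[Si](CC)(CC)CC | intermediate
9 | lithium 11-(triethylsilyloxy)-5α-eudesma-3,8-dien-3-olate | [Li+].[O-]C1=C(C)[C@@H]2C[C@H](C(C)(C)O[Si](CC)(CC)CC)C=C[C@@]2(C)CC1 | intermediate
10 | 3-(trimethylsilyloxy)-11-(triethylsilyloxy)-5α-eudesma-3,8-diene | C[Si](C)(C)OC1=C(C)[C@@H]2C[C@H](C(C)(C)O[Si](CC)(CC)CC)C=C[C@@]2(C)CC1 | intermediate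
11 | 4α-(trimethylsilyloxy)-11-(triethylsilyloxy)-5α-eudesm-8-en-3-one | O=C1CC[C@]2(C)C=C[C@@H](C(C)(C)O[Si](CC)(CC)CC)C[C@H]2[C@]1(C)O[Si](C)(C)C | intermediate
12 | 4α,11-dihydroxy-5α-eudesm-8-en-3-one | O=C1CC[C@]2(C)C=C[C@@H](C(C)(C)O)C[C@H]2[C@]1(C)O | intermediate
13 | 5α-eudesm-8-ene-3β,4α,11-triol | O[C@H]1CC[C@]2(C)C=C[C@@H](C(C)(C)O)C[C@H]2[C@]1(C)O | intermediate
14 | (R)-2-methylbutanoic acid | CC[C@@H](C)C(=O)O | starting material
15 | 4α,11-dihydroxy-5α-eudesm-8-en-3β-yl (R)-2-methylbutanoate | CC[C@@H](C)C(=O)O[C@H]1CC[C@]2(C)C=C[C@@H](C(C)(C)O)C[C@H]2[C@]1(C)O | intermediate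
16 | 4α,11-bis(dimethylsilyloxy)-5α-eudesm-8-en-3β-yl (R)-2-methylbutanoate | CC[C@@H](C)C(=O)O[C@H]1CC[C@]2(C)C=C[C@@H](C(C)(C)O[SiH](C)C)C[C@H]2[C@]1(C)O[SiH](C)C | intermediate
17 | oxasilolane: SiMe2 bonded to C8β and to O11 (1-oxa-2-silacyclopentane cis-fused at C7–C8), 4α-dimethylsilyloxy, 3β-(R)-2-methylbutanoate | CC[C@@H](C)C(=O)O[C@H]1CC[C@]2(C)C[C@@H]3[C@H](C[C@H]2[C@]1(C)O[SiH](C)C)C(C)(C)O[Si]3(C)C | intermediate
18 | 4α,8β,11-trihydroxy-5α-eudesman-3β-yl (R)-2-methylbutanoate | CC[C@@H](C)C(=O)O[C@H]1CC[C@]2(C)C[C@@H](O)[C@H](C[C@H]2[C@]1(C)O)C(C)(C)O | intermediate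
19 | 4α,11-dihydroxy-8-oxo-5α-eudesman-3β-yl (R)-2-methylbutanoate | CC[C@@H](C)C(=O)O[C@H]1CC[C@]2(C)CC(=O)[C@H](C[C@H]2[C@]1(C)O)C(C)(C)O | intermediate
20 | 4α,11-dihydroxy-8-oxo-5α-eudesm-6-en-3β-yl (R)-2-methylbutanoate | CC[C@@H](C)C(=O)O[C@H]1CC[C@]2(C)CC(=O)C(C(C)(C)O)=C[C@H]2[C@]1(C)O | target

**Step count**

Total steps: 11. Longest linear sequence: 11 steps (1 → 20).

**Steps most likely to fail**

Step 3. What may go wrong is weak or wrong-sense facial discrimination at C10 by the remote C7 group, with some attack through C6 or C8 as a lesser concern. The fallback replaces substrate control by catalyst control. It sets out from 3 and comes back at 6. Compound 3 is converted with stoichiometric t-BuOK in THF into dienolate 5, which is O-acylated with allyl chloroformate to give allyl (5S)-2-methyl-5-[2-(triethylsilyloxy)propan-2-yl]cyclohexa-1,3-dien-1-yl carbonate F1. Decarboxylative allylic alkylation (Tsuji allylation) with Pd2(dba)3 (zerovalent palladium) and the t-Bu-PHOX enantiomer matched to α-face delivery forms the C1–C10 bond under ligand control and gives (2R,5S)-2-allyl-2-methyl-5-[2-(triethylsilyloxy)propan-2-yl]cyclohex-3-en-1-one F2. Hydroboration of the terminal olefin with 9-BBN and oxidation with NaBO3 give the primary alcohol (2R,5S)-2-(3-hydroxypropyl)-2-methyl-5-[2-(triethylsilyloxy)propan-2-yl]cyclohex-3-en-1-one F3. Dess–Martin oxidation gives the aldehyde 3-[(1R,4S)-1-methyl-2-oxo-4-[2-(triethylsilyloxy)propan-2-yl]cyclohex-5-en-1-yl]propanal F4. EtMgBr at −78 °C adds to the aldehyde in preference to the hindered ring ketone and gives (2R,5S)-2-(3-hydroxypentyl)-2-methyl-5-[2-(triethylsilyloxy)propan-2-yl]cyclohex-3-en-1-one F5. A second Dess–Martin oxidation returns 6.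

Step 9. What may go wrong is slow or misdirected insertion of the hindered ring olefin into the tethered Si–H bond, or olefin migration on platinum. The fallback replaces the tether by a hydroxyl-directed epoxidation and a stereoelectronically controlled reduction. It sets out from 13 and comes back at 18. VO(acac)2 and t-BuOOH in CH2Cl2, directed by the homoallylic C11 hydroxyl, should give 8β,9β-epoxy-5α-eudesmane-3β,4α,11-triol F6. LiAlH4 in THF should open it trans-diaxially (Fürst–Plattner), hydride entering at C9 from the α-face, to give 5α-eudesmane-3β,4α,8β,11-tetraol F7. Esterification with 14 (DCC, DMAP) should take place at the equatorial C3 hydroxyl, the axial C8 hydroxyl being screened by the C10 methyl and the C7 side chain, and gives 18.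

Step 11. What may go wrong is loss of water from the tertiary aldol unit, or retro-aldol cleavage, before the hindered C7 enol is oxidised. The fallback makes the dehydration deliberate and returns the oxygen by an ene reaction. It sets out from 19 and comes back at 20. Catalytic p-TsOH in CH2Cl2 gives 4α-hydroxy-8-oxo-5α-eudesm-7(11)-en-3β-yl (R)-2-methylbutanoate F8. Sensitised photo-oxygenation (O2, tetraphenylporphyrin, visible light, CH2Cl2, 0 °C; Schenck ene reaction) should place oxygen on C11 and take hydrogen from C6, the group geminal to the carbonyl, to give 11-hydroperoxy-4α-hydroxy-8-oxo-5α-eudesm-6-en-3β-yl (R)-2-methylbutanoate F9. Reduction with PPh3 gives 20.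

**Further compounds**

F1 | step 3 | allyl (5S)-2-methyl-5-[2-(triethylsilyloxy)propan-2-yl]cyclohexa-1,3-dien-1-yl carbonate | C=CCOC(=O)OC1=C(C)C=C[C@H](C1)C(C)(C)O[Si](CC)(CC)CC
F2 | step 3 | (2R,5S)-2-allyl-2-methyl-5-[2-(triethylsilyloxy)propan-2-yl]cyclohex-3-en-1-one | C=CC[C@]1(C)C=C[C@H](CC1=O)C(C)(C)O[Si](CC)(CC)CC
F3 | step 3 | (2R,5S)-2-(3-hydroxypropyl)-2-methyl-5-[2-(triethylsilyloxy)propan-2-yl]cyclohex-3-en-1-one | OCCC[C@]1(C)C=C[C@H](CC1=O)C(C)(C)O[Si](CC)(CC)CC
F4 | step 3 | 3-[(1R,4S)-1-methyl-2-oxo-4-[2-(triethylsilyloxy)propan-2-yl]cyclohex-5-en-1-yl]propanal | O=CCC[C@]1(C)C=C[C@H](CC1=O)C(C)(C)O[Si](CC)(CC)CC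
F5 | step 3 | (2R,5S)-2-(3-hydroxypentyl)-2-methyl-5-[2-(triethylsilyloxy)propan-2-yl]cyclohex-3-en-1-one (carbinol centre not defined) | CCC(O)CC[C@]1(C)C=C[C@H](CC1=O)C(C)(C)O[Si](CC)(CC)CC
F6 | step 9 | 8β,9β-epoxy-5α-eudesmane-3β,4α,11-triol | O[C@H]1CC[C@]2(C)[C@H]3O[C@H]3[C@@H](C(C)(C)O)C[C@H]2[C@]1(C)O
F7 | step 9 | 5α-eudesmane-3β,4α,8β,11-tetraol | O[C@H]1CC[C@]2(C)C[C@@H](O)[C@H](C[C@H]2[C@]1(C)O)C(C)(C)O
F8 | step 11 | 4α-hydroxy-8-oxo-5α-eudesm-7(11)-en-3β-yl (R)-2-methylbutanoate | CC[C@@H](C)C(=O)O[C@H]1CC[C@]2(C)CC(=O)C(=C(C)C)C[C@H]2[C@]1(C)O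
F9 | step 11 | 11-hydroperoxy-4α-hydroxy-8-oxo-5α-eudesm-6-en-3β-yl (R)-2-methylbutanoate | CC[C@@H](C)C(=O)O[C@H]1CC[C@]2(C)CC(=O)C(C(C)(C)OO)=C[C@H]2[C@]1(C)O
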